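**Retrosynthetic overview**
1. Target ⇒ acyclic lactol/phosphonate 18: the C11=C12 bond and the lactone C–O bond are opened together. Forward, one Z-selective intramolecular Horner–Wadsworth–Emmons (HWE) reaction closes the 14-membered carbocycle and the butenolide lactonises in the same flask (last step).
2. 18 ⇒ allyl carbinol 17 + vinyl lactol 6 by E-selective cross-metathesis at C6=C7.
3. 6 ⇒ (S)-linalool: C8 from the chiral pool, C10–OH by L-proline α-aminoxylation.
4. 17 ⇒ (S)-terpinen-4-ol + Ando phosphonoacetate 11: C1 from the chiral pool, ozonolytic ring opening, C2=C3 by IBX dehydrogenation, C4 by catalytic asymmetric allylboration.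
5. Ring order: no target ring exists before step 9; there the carbocycle closes first and the butenolide immediately after.

Atom numbers C1–C14 and C20 in the text are cembrane numbers of the target (C1 carries the isopropyl group, C20 is the lactone carbonyl).

Assumption: (S)-(+)-linalool and (S)-(+)-terpinen-4-ol are used at ≥98 % ee; commercial lots from essential oils of lower ee are enriched before use.

**Step 1**
Reactants: 1 (S)-(+)-linalool
Product: 4 (5S)-5-ethenyl-5-methyloxolan-2-ol (anomer mixture), via ozonide 2 (not isolated), via hydroxy aldehyde 3 (not isolated)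
Conditions: O3 (1 equiv, Sudan III end point), CH2Cl2, −78 °C; Me2S, −78 °C → rt
Reagents that add atoms: ozone, [O-][O+]=O
Why: Criegee ozonolysis is selective for the electron-rich trisubstituted alkene over the hindered vinyl group, and the γ-hydroxy aldehyde closes to the lactol; C8 comes unchanged from the chiral pool.

**Step 2**
Reactants: 4 (5S)-5-ethenyl-5-methyloxolan-2-ol
Product: 6 (3R,5S)-5-ethenyl-5-methyloxolane-2,3-diol (anomer mixture), via aminooxy lactol 5 (not isolated)
Conditions: L-proline (20 mol %), PhNO (1 equiv, slow addition), DMSO, rt; then CuSO4·5H2O (30 mol %), MeOH, 0 °C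
Reagents that add atoms: nitrosobenzene, O=Nc1ccccc1
Why: Proline-catalysed α-aminoxylation (enamine catalysis; the lactol reacts through its open form) with L-proline gives the (R)-α-oxy centre (C10) under catalyst control, and Cu(II) then cleaves the N–O bond without touching the vinyl group.

**Step 3**
Reactants: 7 (S)-(+)-terpinen-4-ol
Product: 9 (3S)-3-(propan-2-yl)heptane-1,3,6-triol (C6 epimers), via ozonide 8 (not isolated)
Conditions: O3, CH2Cl2, −78 °C; then NaBH4, MeOH, −78 → 0 °C
Reagents that add atoms: ozone, [O-][O+]=O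
Why: Ozonolysis with reductive NaBH4 work-up opens the cyclohexene to the C13 primary and C4 secondary alcohols while the tertiary carbinol C1 is carried over from the chiral pool (the C4 epimer mixture is erased in step 6).

**Step 4**
Reactants: 9 (3S)-3-(propan-2-yl)heptane-1,3,6-triol
Product: 10 (5S)-7-iodo-5-(propan-2-yl)heptane-2,5-diol
Conditions: I2 (1.05 equiv), PPh3, imidazole, THF–MeCN, −10 → 0 °C
Reagents that add atoms: iodine, II
Why: Appel reaction; with one equivalent of reagent at low temperature the primary alcohol is converted far faster than the secondary and tertiary ones.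

**Step 5**
Reactants: 10 (5S)-7-iodo-5-(propan-2-yl)heptane-2,5-diol; 11 ethyl 2-[bis(2-methylphenoxy)phosphoryl]acetate
Product: 13 ethyl (5S)-2-[bis(2-methylphenoxy)phosphoryl]-5,8-dihydroxy-5-(propan-2-yl)nonanoate (C2 and C8 epimers), via sodium enolate 12 (not isolated)
Conditions: 11 (1.5 equiv), NaH, DMF, 0 °C; then 10, 45 °C
Reagents that add atoms: none
Why: SN2 C-alkylation of the soft phosphonoacetate enolate by the primary iodide forms C12–C13; the carbanion is too weakly basic to deprotonate the hydroxyls, so oxetane formation and P–OAr exchange are avoided.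

**Step 6**
Reactants: 13 ethyl (5S)-2-[bis(2-methylphenoxy)phosphoryl]-5,8-dihydroxy-5-(propan-2-yl)nonanoate
Product: 15 ethyl (5S,6E)-2-[bis(2-methylphenoxy)phosphoryl]-5-hydroxy-8-oxo-5-(propan-2-yl)non-6-enoate, via saturated ketone 14 (not isolated)
Conditions: IBX (3.5 equiv), 4-methoxypyridine N-oxide, DMSO, 25 °C
Reagents that add atoms: none
Why: IBX oxidises the secondary alcohol to the methyl ketone and then dehydrogenates it (Nicolaou IBX·MPO dehydrogenation); only the C2–C3 side has the β-hydrogen needed, so the E-enone is the only possible regioisomer, and the tertiary OH, ester and phosphonate are inert.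

**Step 7**
Reactants: 15 ethyl (5S,6E)-2-[bis(2-methylphenoxy)phosphoryl]-5-hydroxy-8-oxo-5-(propan-2-yl)non-6-enoate
Product: 17 ethyl (5S,6E,8R)-2-[bis(2-methylphenoxy)phosphoryl]-5,8-dihydroxy-8-methyl-5-(propan-2-yl)undeca-6,10-dienoate, via borate ester 16 (not isolated)
Conditions: allylB(Oi-Pr)2 (2.5 equiv), (R)-3,3′-Br2-BINOL (15 mol %), PhCF3–PhMe, −35 °C; aq. work-up
Reagents that add atoms: allyldiisopropoxyborane, C=CCB(OC(C)C)OC(C)C
Why: Schaus BINOL-catalysed asymmetric allylboration of a methyl alkenyl ketone through a closed chair transition state delivers allyl to the Re face of the ketone and sets the (R)-carbinol (C4), using the catalyst enantiomer that gives (R)-2-phenylpent-4-en-2-ol from acetophenone (the antipode is used if the facial sense proves reversed).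

**Step 8**
Reactants: 17 ethyl (5S,6E,8R)-2-[bis(2-methylphenoxy)phosphoryl]-5,8-dihydroxy-8-methyl-5-(propan-2-yl)undeca-6,10-dienoate; 6 (3R,5S)-5-ethenyl-5-methyloxolane-2,3-diol (3 equiv)
Product: 18 ethyl (5S,6E,8R,10E)-2-[bis(2-methylphenoxy)phosphoryl]-11-[(2S,4R)-4,5-dihydroxy-2-methyloxolan-2-yl]-5,8-dihydroxy-8-methyl-5-(propan-2-yl)undeca-6,10-dienoate
Conditions: Hoveyda–Grubbs II (10 mol %), p-benzoquinone (10 mol %), CH2Cl2, 40 °C
Reagents that add atoms: none
Why: Olefin cross-metathesis between a Type I allyl group and a vinyl group on a fully substituted allylic carbon that cannot homodimerise; the C2=C3 alkene flanked by two quaternary carbons is inert and the quaternary neighbour enforces E geometry at C6=C7.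

**Step 9**
Reactants: 18 ethyl (5S,6E,8R,10E)-2-[bis(2-methylphenoxy)phosphoryl]-11-[(2S,4R)-4,5-dihydroxy-2-methyloxolan-2-yl]-5,8-dihydroxy-8-methyl-5-(propan-2-yl)undeca-6,10-dienoate
Product: 21 (1S,2E,4R,6E,8S,10R)-1,4,8-trihydroxycembra-2,6,11-trien-20,10-olide (CHEBI:68873), via open-chain aldehyde 19 (not isolated), via macrocyclic Z-hydroxy ester 20 (not isolated)
Conditions: NaI (3 equiv), DBU (2 equiv), THF, 0 °C → rt, 18 added over 12 h to 1 mM; AcOH quench
Reagents that add atoms: none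
Why: Ando-type Z-selective intramolecular Horner–Wadsworth–Emmons reaction on the aldehyde released from the lactol closes the 14-membered carbocycle with the ester cis to C10, and the C10 hydroxyl then lactonises to the butenolide in the same flask; slow lactol opening keeps the aldehyde concentration low and no stereocentre is touched.

**Compound list**
1 | (S)-(+)-linalool, (3S)-3,7-dimethylocta-1,6-dien-3-ol | C=C[C@@](C)(O)CCC=C(C)C | starting material
2 | ozonide of 1, 3-[(3S)-3-hydroxy-3-methylpent-4-en-1-yl]-5,5-dimethyl-1,2,4-trioxolane | C=C[C@@](C)(O)CCC1OOC(C)(C)O1 | intermediate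
3 | (4S)-4-hydroxy-4-methylhex-5-enal | C=C[C@@](C)(O)CCC=O | intermediate
4 | (5S)-5-ethenyl-5-methyloxolan-2-ol (anomers) | C=C[C@]1(C)CCC(O)O1 | intermediate
5 | (3R,5S)-3-(anilinooxy)-5-ethenyl-5-methyloxolan-2-ol | C=C[C@]1(C)C[C@@H](ONc2ccccc2)C(O)O1 | intermediate
6 | (3R,5S)-5-ethenyl-5-methyloxolane-2,3-diol (anomers) | C=C[C@]1(C)C[C@@H](O)C(O)O1 | intermediate
7 | (S)-(+)-terpinen-4-ol, (1S)-4-methyl-1-(propan-2-yl)cyclohex-3-en-1-ol | CC(C)[C@]1(O)CCC(C)=CC1 | starting material
8 | ozonide of 7, (3S)-6-methyl-3-(propan-2-yl)-7,8,9-trioxabicyclo[4.2.1]nonan-3-ol | CC(C)[C@]1(O)CCC2(C)OOC(O2)C1 | intermediate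
9 | (3S)-3-(propan-2-yl)heptane-1,3,6-triol (C6 epimers) | CC(C)[C@](CCO)(O)CCC(C)O | intermediate
10 | (5S)-7-iodo-5-(propan-2-yl)heptane-2,5-diol (C2 epimers) | CC(C)[C@](CCI)(O)CCC(C)O | intermediate
11 | ethyl 2-[bis(2-methylphenoxy)phosphoryl]acetate (Ando reagent) | CCOC(=O)CP(=O)(Oc1ccccc1C)Oc1ccccc1C | starting material
12 | sodium enolate of 11 | CCOC(=O)[CH-]P(=O)(Oc1ccccc1C)Oc1ccccc1C.[Na+] | intermediate
13 | ethyl (5S)-2-[bis(2-methylphenoxy)phosphoryl]-5,8-dihydroxy-5-(propan-2-yl)nonanoate (C2, C8 epimers) | CC(C)[C@](CCC(C(=O)OCC)P(=O)(Oc1ccccc1C)Oc1ccccc1C)(O)CCC(C)O | intermediate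
14 | ethyl (5S)-2-[bis(2-methylphenoxy)phosphoryl]-5-hydroxy-8-oxo-5-(propan-2-yl)nonanoate | CC(C)[C@](CCC(C(=O)OCC)P(=O)(Oc1ccccc1C)Oc1ccccc1C)(O)CCC(C)=O | intermediate
15 | ethyl (5S,6E)-2-[bis(2-methylphenoxy)phosphoryl]-5-hydroxy-8-oxo-5-(propan-2-yl)non-6-enoate | CC(C)[C@](CCC(C(=O)OCC)P(=O)(Oc1ccccc1C)Oc1ccccc1C)(O)/C=C/C(C)=O | intermediate
16 | 8-O-(diisopropoxyboryl) derivative of 17 | CC(C)[C@](CCC(C(=O)OCC)P(=O)(Oc1ccccc1C)Oc1ccccc1C)(O)/C=C/[C@](C)(OB(OC(C)C)OC(C)C)CC=C | intermediate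
17 | ethyl (5S,6E,8R)-2-[bis(2-methylphenoxy)phosphoryl]-5,8-dihydroxy-8-methyl-5-(propan-2-yl)undeca-6,10-dienoate | CC(C)[C@](CCC(C(=O)OCC)P(=O)(Oc1ccccc1C)Oc1ccccc1C)(O)/C=C/[C@](C)(O)CC=C | intermediate
18 | ethyl (5S,6E,8R,10E)-2-[bis(2-methylphenoxy)phosphoryl]-11-[(2S,4R)-4,5-dihydroxy-2-methyloxolan-2-yl]-5,8-dihydroxy-8-methyl-5-(propan-2-yl)undeca-6,10-dienoate | CC(C)[C@](CCC(C(=O)OCC)P(=O)(Oc1ccccc1C)Oc1ccccc1C)(O)/C=C/[C@](C)(O)C/C=C/[C@]2(C)C[C@@H](O)C(O)O2 | intermediate
19 | ethyl (5S,6E,8R,10E,12S,14R)-2-[bis(2-methylphenoxy)phosphoryl]-5,8,12,14-tetrahydroxy-8,12-dimethyl-15-oxo-5-(propan-2-yl)pentadeca-6,10-dienoate | CC(C)[C@](CCC(C(=O)OCC)P(=O)(Oc1ccccc1C)Oc1ccccc1C)(O)/C=C/[C@](C)(O)C/C=C/[C@@](C)(O)C[C@@H](O)C=O | intermediate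
20 | ethyl (1Z,3R,5S,6E,9R,10E,12S)-3,5,9,12-tetrahydroxy-5,9-dimethyl-12-(propan-2-yl)cyclotetradeca-1,6,10-triene-1-carboxylate | CC(C)[C@]1(O)/C=C/[C@](C)(O)C/C=C/[C@@](C)(O)C[C@@H](O)/C=C(/CC1)C(=O)OCC | intermediate
21 | (1S,2E,4R,6E,8S,10R)-1,4,8-trihydroxycembra-2,6,11-trien-20,10-olide (CHEBI:68873) | CC(C)[C@]1(O)/C=C/[C@](C)(O)C/C=C/[C@@](C)(O)C[C@@H]2C=C(CC1)C(=O)O2 | target

**Totals**
Total step count: 9. Longest linear sequence: 7 steps (7 → 21, steps 3–9).

**Three steps most likely to fail**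

Step 9 (HWE macrocyclisation/lactonisation). Ring strain may override the Ando reagent and give the E-enoate, which cannot lactonise; oligomerisation, base-induced epimerisation at C10 and oxa-Michael addition of the C8 hydroxyl to the butenolide are the other risks. Fallback: setting out from 18, close the ring under equilibrating Masamune–Roush conditions (LiCl, i-Pr2NEt, MeCN, 40 °C, 1 mM) and take the macrocyclic E-hydroxy ester F1. Irradiate F1 (300 nm, MeCN, acetophenone sensitiser); the contra-thermodynamic E→Z isomerisation is driven by irreversible lactonisation of the Z isomer, which comes back to the route at 20 and so at 21.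

Step 8 (cross-metathesis). The vinyl group on the fully substituted lactol carbon may be too hindered for an intermolecular metathesis. Fallback: reverse the order of the two unions. Setting out from 17 (with 6), intermolecular Ando olefination (NaI, DBU, THF, 0 °C) gives the acyclic Z-hydroxy ester F2, which lactonises in the flask to the butenolide diene F3. Ring-closing metathesis of F3 (Hoveyda–Grubbs II, PhMe, 2 mM, 60 °C; the butenolide and C2=C3 alkenes are inert) then joins C6 and C7 intramolecularly and comes back at 21.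

Step 6 (IBX oxidation/dehydrogenation). The dehydrogenation half may stall on the cyclic hemiketal form of the γ-hydroxy ketone or attack the phosphonoacetate C–H. Fallback: setting out from 13, Dess–Martin oxidation (CH2Cl2, NaHCO3, rt) stops at saturated ketone 14, now isolated. PhSeCl in EtOAc (rt) selenenylates through the more substituted enol to give the α-phenylselanyl ketone F4. H2O2/pyridine (CH2Cl2, 0 °C) oxidises it to the selenoxide F5, whose syn-elimination (possible only towards C2) comes back at 15.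

**Further compounds**
F1 | step 9 | ethyl (1E,3R,5S,6E,9R,10E,12S)-3,5,9,12-tetrahydroxy-5,9-dimethyl-12-(propan-2-yl)cyclotetradeca-1,6,10-triene-1-carboxylate | CC(C)[C@]1(O)/C=C/[C@](C)(O)C/C=C/[C@@](C)(O)C[C@@H](O)/C=C(\CC1)C(=O)OCC
F2 | step 8 | ethyl (2Z,4R,6S)-2-[(3S,4E,6R)-3,6-dihydroxy-6-methyl-3-(propan-2-yl)nona-4,8-dien-1-yl]-4,6-dihydroxy-6-methylocta-2,7-dienoate | CC(C)[C@](CC/C(C(=O)OCC)=C/[C@H](O)C[C@](C)(O)C=C)(O)/C=C/[C@](C)(O)CC=C
F3 | step 8 | (5R)-3-[(3S,4E,6R)-3,6-dihydroxy-6-methyl-3-(propan-2-yl)nona-4,8-dien-1-yl]-5-[(2S)-2-hydroxy-2-methylbut-3-en-1-yl]furan-2(5H)-one | CC(C)[C@](CCC1=C[C@@H](C[C@](C)(O)C=C)OC1=O)(O)/C=C/[C@](C)(O)CC=C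
F4 | step 6 | ethyl (5R)-2-[bis(2-methylphenoxy)phosphoryl]-5-hydroxy-8-oxo-7-(phenylselanyl)-5-(propan-2-yl)nonanoate | CC(C)[C@](CCC(C(=O)OCC)P(=O)(Oc1ccccc1C)Oc1ccccc1C)(O)CC([Se]c1ccccc1)C(C)=O
F5 | step 6 | ethyl (5R)-7-(benzeneseleninyl)-2-[bis(2-methylphenoxy)phosphoryl]-5-hydroxy-8-oxo-5-(propan-2-yl)nonanoate | CC(C)[C@](CCC(C(=O)OCC)P(=O)(Oc1ccccc1C)Oc1ccccc1C)(O)CC([Se](=O)c1ccccc1)C(C)=O
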